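(All runs are simulated from invented constants; scatter was added.)

**One-step world.** In a one-step world, substrate lost is target made, so the two would sum to the whole charge. In the midnight run at 40.0 min they sum to 65.0%, so substrate also leaves by another way.

| setting | midnight | spring | north-west | south-west | north |
|---|---|---|---|---|---|
| substrate | 0.020 M (fed, over 10 min) | 0.020 M (fed, over 10 min) | 0.020 M (fed, over 10 min) | 0.020 M (fed, over 10 min) | 0.020 M (fed, over 10 min) |
| capture agent | 0.57 mM | 3.1 mM | 1.00 mM | 2.00 mM | 4.00 mM |
| remark | run made earlier | run made earlier |  |  |  |
| time |  |  | 80 min | 80 min | 80 min |

| run | time / min | target / % | substrate / % |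
|---|---|---|---|
| midnight | 10.0 | 3 | 91 |
| midnight | 20.0 | 9 | 71 |
| midnight | 30.0 | 17 | 55 |
| midnight | 40.0 | 24 | 41 |
| spring | 3.00 | 0 | 29 |
| spring | 8.00 | 4 | 71 |
| spring | 15.0 | 5 | 79 |
| spring | 40.0 | 19 | 37 |

(readings scatter by 2 percentage points)

* amount of target at the end, in percent of the substrate charged for north-west, south-west, north, in this order
* how the row runs (falls all the way / hardly changes / rises, then falls / falls, then rises / rises all the way)

- a reading or a percentage of target counts all its forms, free or not
- "hardly changes" means that all values lie within two and a half points (for a concentration: within two and a half percent of the largest)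
- percentages count the whole charge, also what has not yet gone in

**Branch share.** We therefore work with the fraction left. Define the branch share φ, the selectivity of the substrate's loss toward target, as target made per substrate lost. Pooling the midnight and spring readings at 40.0 min gives φ = 0.352, a reading that carries their scatter. If φ holds, target at the end is φ times the fraction of substrate gone.

**The bracket.** Substrate cannot be lost beyond the whole charge, so the ceiling is 35.2%. If loss stopped at 40.0 min, with 39.0% left on average, the floor would be 21.5%. To tighten it, the midnight run falls from 91% to 41% after the feed, a first-order constant k = 0.0266 min⁻¹. That leaves 13.5% at 80 min, so our own estimate is 30.5%.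

The midnight and spring targets differ by 5 percentage points, on readings each good to 2 points. We read that as scatter and hold φ the same in the three flasks, so our row hardly changes. Our risk is north, whose capture agent lies above spring's.

**The forecast.** It gives 52%, 48% and 42%, and says the row falls all the way, on the ground that “More agent gives less target”. Even its 42% lies above our ceiling, outside the bracket.

**The flask.** North-west, south-west and north end at 28.7%, 28.7% and 28.7%: the row hardly changes.

    crystals ⇌ target, rate k1*(cs1 - [target]) while solid is left; crystals form when [target] > cs1 (solubility = 10.0 mM, k = 0.00770 s⁻¹)
    intermediate A → side product (k = 5.80 × 10⁻⁵ s⁻¹)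
    intermediate A ⇌ intermediate B (K = 2.40, k = 1.10 × 10⁻⁴ s⁻¹)
    substrate → intermediate A (k = 2.70 × 10⁻⁴ s⁻¹)
    capture agent + intermediate B → trapped intermediate (k = 0.00230 M⁻¹ s⁻¹)
    substrate → target (k = 1.40 × 10⁻⁴ s⁻¹)

**Same share.** In north-west, 15.8% of substrate stands at 80.0 min, so φ gives 29.6%, close to the 28.7% found. The capture agent reacts with intermediate B, and in north-west that step makes no difference to target. North shows the ceiling: at 800 min, with substrate at 0%, it holds 34.1% of target against φ's 35.2%. Its reading at 80.0 min stands lower by 5.4 points.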